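**Strategy.** The ring is numbered C1 (stereocentre) to C14, with C15 the side-chain methylene carbon. The E-trisubstituted C11=C12 alkene and the adjoining C13–C14 bond of the 14-membered carbocycle are read as the product of a Claisen shift. The carbocycle is therefore traced back to a 14-membered lactone in which a sacrificial carboxyl on C14 is esterified to an isopropenyl carbinol at C11. One Ireland–Claisen rearrangement of its silyl ketene acetal forms C13–C14, creates the E alkene and turns the lactone into the carbocycle; radical decarboxylation then gives the target. The lactone is assembled from a rhodium-set C1 lactone and a neryl acetate-derived phosphonate by E-selective olefination and macrolactonisation.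

Key step: step 14

Remark: C11 is carried as both epimers because it becomes sp2 in step 14, and (S)-BINAP is assumed to deliver the (S)-lactone 7 by analogy with its sense of induction on cyclic enones (the ligand antipode would be used otherwise). The C10 unit of neryl acetate supplies only C6–C13, so C5 is added by a one-carbon homologation (step 8).

Step 1
Reactants: 1 6-methylhept-5-en-2-one
Product: 2 N'-[(2E)-6-methylhept-5-en-2-ylidene]-2,4,6-tri(propan-2-yl)benzenesulfonohydrazide
Conditions: 2,4,6-triisopropylbenzenesulfonyl hydrazide, HCl (cat.), MeOH, rt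
Reagents that add atoms: 2,4,6-tri(propan-2-yl)benzenesulfonohydrazide, CC(C)c1cc(C(C)C)c(S(=O)(=O)NN)c(C(C)C)c1
Why: Acid-catalysed hydrazone condensation of a methyl ketone is reliable, leaves the trisubstituted alkene untouched and should give mainly the E hydrazone needed for the next step.

Step 2
Reactants: 2 N'-[(2E)-6-methylhept-5-en-2-ylidene]-2,4,6-tri(propan-2-yl)benzenesulfonohydrazide
Product: 5 potassium trifluoro(6-methylhepta-1,5-dien-2-yl)borate, via alkenyllithium 3 (not isolated), via lithium alkenylborate 4 (not isolated)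
Conditions: n-BuLi (2.1 equiv), TMEDA/hexane, −78 to 0 °C; B(OiPr)3, −78 °C to rt; aq KHF2, MeOH
Reagents that add atoms: triisopropyl borate, CC(C)OB(OC(C)C)OC(C)C; potassium hydrogen difluoride, F.[F-].[K+]
Why: In this Shapiro reaction the second equivalent of base removes a proton from the methyl group syn to the sulfonamide nitrogen, loss of sulfinate and N2 gives the 1-alken-2-yllithium regiospecifically, and borylation followed by fluoride exchange gives a bench-stable alkenyltrifluoroborate.

Step 3
Reactants: 5 potassium trifluoro(6-methylhepta-1,5-dien-2-yl)borate; 6 5,6-dihydro-2H-pyran-2-one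
Product: 7 (4S)-4-(6-methylhepta-1,5-dien-2-yl)oxan-2-one
Conditions: [Rh(cod)2]PF6 (3 mol%), (S)-BINAP (3.3 mol%), toluene/H2O 10:1, 105 °C
Reagents that add atoms: none
Why: In this rhodium-catalysed asymmetric 1,4-addition of an alkenylboron reagent to an α,β-unsaturated lactone (Hayashi–Miyaura reaction) the alkenylrhodium–BINAP complex should add to one enantioface of the cis-locked enoate and the oxa-π-allylrhodium is hydrolysed by water, so the ligand sets C1 (S in 7, R in the target only because CIP priorities change).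

Step 4
Reactants: 7 (4S)-4-(6-methylhepta-1,5-dien-2-yl)oxan-2-one
Product: 9 prop-2-enyl (3S)-5-hydroxy-3-(6-methylhepta-1,5-dien-2-yl)pentanoate, via potassium hydroxy-carboxylate 8 (not isolated)
Conditions: KOH (1.05 equiv), MeOH/H2O, rt; evaporate; allyl bromide, DMF, rt
Reagents that add atoms: potassium hydroxide, [K+].[OH-]; allyl bromide, C=CCBr
Why: Saponification of the δ-lactone and SN2 O-alkylation of the carboxylate salt differentiate the two arms of C1 in one operation, leave the primary alcohol free and install an ester that can later be removed under neutral conditions.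

Step 5
Reactants: 9 prop-2-enyl (3S)-5-hydroxy-3-(6-methylhepta-1,5-dien-2-yl)pentanoate
Product: 10 prop-2-enyl (3S)-3-(6-methylhepta-1,5-dien-2-yl)-5-oxopentanoate
Conditions: TEMPO (10 mol%), PhI(OAc)2 (1.1 equiv), CH2Cl2, rt
Reagents that add atoms: none
Why: The TEMPO-catalysed oxoammonium oxidation stops at the aldehyde, tolerates the alkenes and the allyl ester, and its near-neutral medium should avoid relactonisation of the hydroxy ester.

Step 6
Reactants: 11 neryl acetate
Product: 12 (2Z)-5-(3,3-dimethyloxiran-2-yl)-3-methylpent-2-en-1-yl acetate (racemic)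
Conditions: mCPBA (1.05 equiv), NaHCO3, CH2Cl2, 0 °C
Reagents that add atoms: mCPBA, OOC(=O)c1cccc(Cl)c1
Why: In this Prilezhaev epoxidation the distal trisubstituted alkene is the more electron-rich one because the C2–C3 alkene is deactivated by the allylic acetoxy group, so mono-epoxidation should occur at the terminus.

Step 7
Reactants: 12 (2Z)-5-(3,3-dimethyloxiran-2-yl)-3-methylpent-2-en-1-yl acetate
Product: 13 (2Z)-6-hydroxy-3,7-dimethylocta-2,7-dien-1-yl acetate (racemic)
Conditions: Al(OiPr)3 (1.5 equiv), toluene, 110 °C; aq Rochelle salt work-up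
Reagents that add atoms: none
Why: In this aluminium alkoxide-mediated epoxide-to-allylic alcohol isomerisation the metal coordinates the epoxide oxygen and a methyl proton is removed through a cyclic transition state as the tertiary C–O bond opens, which gives the isopropenyl carbinol (future C11–C13) as known for terminal epoxides of prenyl acetates.

Step 8
Reactants: 13 (2Z)-6-hydroxy-3,7-dimethylocta-2,7-dien-1-yl acetate; 14 (chloromethyl)dimethyl(propan-2-yloxy)silane
Product: 17 (3Z)-4,8-dimethylnona-3,8-diene-1,7-diol, via Grignard reagent 15 (not isolated), via alkoxysilane 16 (not isolated)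
Conditions: 14, Mg, THF; then 13, Li2CuCl4 (5 mol%), THF, −20 to 0 °C (3 equiv of 15); then 30% H2O2, KF, KHCO3, MeOH/THF, rt
Reagents that add atoms: hydrogen peroxide, OO
Why: Copper-catalysed SN2-type allylic substitution of the primary acetate by the silylmethyl Grignard reagent (a hydroxymethyl anion equivalent) followed by Tamao–Fleming oxidation of the C–Si bond adds the missing carbon C5 with the Z alkene expected to be retained, the free carbinol merely consuming one equivalent of Grignard reagent.

Step 9
Reactants: 17 (3Z)-4,8-dimethylnona-3,8-diene-1,7-diol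
Product: 18 (3Z)-7-hydroxy-4,8-dimethylnona-3,8-dien-1-yl 4-methylbenzenesulfonate
Conditions: TsCl (1.05 equiv), Et3N, DMAP (cat.), CH2Cl2, 0 °C
Reagents that add atoms: TsCl, Cc1ccc(cc1)S(=O)(=O)Cl
Why: O-Sulfonylation is much faster at the unhindered primary alcohol than at the secondary carbinol flanked by the isopropenyl group, so one equivalent of TsCl at low temperature should give the mono-tosylate.

Step 10
Reactants: 18 (3Z)-7-hydroxy-4,8-dimethylnona-3,8-dien-1-yl 4-methylbenzenesulfonate; 19 methyl 2-(diethoxyphosphoryl)acetate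
Product: 21 methyl (5Z)-2-(diethoxyphosphoryl)-9-hydroxy-6,10-dimethylundeca-5,10-dienoate (mixture of diastereomers), via sodium phosphonoacetate 20 (not isolated)
Conditions: 19 (3 equiv), NaH (2.8 equiv), DMF, 0 °C; then 18, 65 °C
Reagents that add atoms: none
Why: This is an SN2 alkylation of a stabilised phosphonoacetate carbanion by a primary tosylate, in which the excess of carbanion suppresses dialkylation and the anion is too weak a base to deprotonate the free secondary alcohol.

Step 11
Reactants: 10 prop-2-enyl (3S)-3-(6-methylhepta-1,5-dien-2-yl)-5-oxopentanoate; 21 methyl (5Z)-2-(diethoxyphosphoryl)-9-hydroxy-6,10-dimethylundeca-5,10-dienoate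
Product: 22 prop-2-enyl (3S,5E,9Z)-13-hydroxy-6-(methoxycarbonyl)-10,14-dimethyl-3-(6-methylhepta-1,5-dien-2-yl)pentadeca-5,9,14-trienoate (both C13 epimers)
Conditions: LiCl, DBU, MeCN, rt
Reagents that add atoms: none
Why: In this Horner–Wadsworth–Emmons olefination under Masamune–Roush conditions, reversible addition of the lithium-chelated phosphonate anion and elimination through the less crowded oxaphosphetane should favour the E enoate (C2 trans to CO2Me), the mild base tolerates the free carbinol, the allyl ester and the enolisable aldehyde, and any Z isomer would be removed by chromatography.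

Step 12
Reactants: 22 prop-2-enyl (3S,5E,9Z)-13-hydroxy-6-(methoxycarbonyl)-10,14-dimethyl-3-(6-methylhepta-1,5-dien-2-yl)pentadeca-5,9,14-trienoate
Product: 23 (3S,5E,9Z)-13-hydroxy-6-(methoxycarbonyl)-10,14-dimethyl-3-(6-methylhepta-1,5-dien-2-yl)pentadeca-5,9,14-trienoic acid (both C13 epimers)
Conditions: Pd(PPh3)4 (5 mol%), morpholine, THF, rt
Reagents that add atoms: none
Why: In this Tsuji–Trost deallylation zerovalent palladium ionises only the allyl ester to a π-allyl complex that morpholine captures, so the methyl enoate and the unactivated allylic alcohol should remain untouched.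

Step 13
Reactants: 23 (3S,5E,9Z)-13-hydroxy-6-(methoxycarbonyl)-10,14-dimethyl-3-(6-methylhepta-1,5-dien-2-yl)pentadeca-5,9,14-trienoic acid
Product: 25 methyl (4S,6E,10Z)-11-methyl-4-(6-methylhepta-1,5-dien-2-yl)-2-oxo-14-(prop-1-en-2-yl)-1-oxacyclotetradeca-6,10-diene-7-carboxylate (both epimers at the carbinol carbon), via mixed anhydride 24 (not isolated)
Conditions: 2,4,6-Cl3C6H2COCl, Et3N, THF, rt; then slow addition to DMAP, toluene, 80 °C (about 1 mM)
Reagents that add atoms: none
Why: In this Yamaguchi macrolactonisation the mixed trichlorobenzoic anhydride acylates DMAP and slow addition at high dilution lets the secondary C11 carbinol close the 14-membered lactone in preference to oligomerisation, with no epimerisable centre next to the activated carboxyl.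

Step 14
Reactants: 25 methyl (4S,6E,10Z)-11-methyl-4-(6-methylhepta-1,5-dien-2-yl)-2-oxo-14-(prop-1-en-2-yl)-1-oxacyclotetradeca-6,10-diene-7-carboxylate
Product: 28 (1S,3E,7Z,11E)-4-(methoxycarbonyl)-8,12-dimethyl-1-(6-methylhepta-1,5-dien-2-yl)cyclotetradeca-3,7,11-triene-14-carboxylic acid (overview numbering, both C14 epimers), via silyl ketene acetal 26 (not isolated), via trimethylsilyl ester 27 (not isolated)
Conditions: TMSCl/Et3N (1:1, premixed), THF, −78 °C, lithium diisopropylamide (1.2 equiv) added slowly; warm to rt, then toluene, 80 °C; 1 M HCl work-up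
Reagents that add atoms: none
Why: Deprotonation of the lactone α-CH2 (C14) in the presence of TMSCl traps the enolate at once as silyl ketene acetal 26, whose C14=C(OSi)–O–C11–C12=C13 array undergoes a concerted suprafacial [3,3] shift on warming, so that C14 bonds to the isopropenyl methylene C13, the C11–O bond breaks and the C11=C12 alkene forms, giving silyl ester 27 and, after hydrolysis, acid 28. The closest known reaction type is the Ireland–Claisen rearrangement of allylic macrolactones to carbocyclic acids. The 14-membered carbocycle is not closed by an exo or endo cyclisation but inside a six-membered pericyclic chair whose termini C14 and C11 are already bridged by the ten-carbon tether C1–C10, so the –C(=O)–O– bridge is exchanged for C13–C12 and the ring size is conserved. The new stereocentre C14 is uncontrolled (it follows the ketene acetal geometry and the C11 epimer) and need not be controlled because step 15 removes it, while C1 is not enolisable and stays intact. The step needs the E geometry at C11=C12, which the chair with the C10 chain pseudo-equatorial at C11 should secure because the axial alternative clashes with the C12 methyl and the silyloxy group. It also needs site-selective enolisation, which should follow from the higher kinetic acidity of the saturated lactone α-protons over the γ-protons of the α-branched E enoate, the small excess of base and the internal silyl quench at −78 °C.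

Step 15
Reactants: 28 (1S,3E,7Z,11E)-4-(methoxycarbonyl)-8,12-dimethyl-1-(6-methylhepta-1,5-dien-2-yl)cyclotetradeca-3,7,11-triene-14-carboxylic acid
Product: 30 methyl (1R,3E,7Z,11E)-8,12-dimethyl-1-(6-methylhepta-1,5-dien-2-yl)cyclotetradeca-3,7,11-triene-4-carboxylate (overview numbering; CNP0163659.1), via thiohydroxamate ester 29 (not isolated)
Conditions: 2-mercaptopyridine N-oxide, DCC, DMAP (cat.), CH2Cl2, 0 °C to rt, dark; then t-BuSH (20 equiv), hν (tungsten lamp), 10 °C
Reagents that add atoms: none
Why: In this Barton reductive decarboxylation the thiohydroxamate ester fragments under visible light to the secondary C14 radical, which should abstract hydrogen from the concentrated thiol far faster than it can cyclise (only 3-exo, 4-exo, 5-endo or slow 6-exo modes are open to it), so both C14 epimers converge on the target with C1 and the three ring alkenes unchanged.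

**Compound list**

1 | 6-methylhept-5-en-2-one | CC(=O)CCC=C(C)C | starting material
2 | N'-[(2E)-6-methylhept-5-en-2-ylidene]-2,4,6-tri(propan-2-yl)benzenesulfonohydrazide | C/C(CCC=C(C)C)=N\NS(=O)(=O)c1c(C(C)C)cc(C(C)C)cc1C(C)C | intermediate
3 | (6-methylhepta-1,5-dien-2-yl)lithium | [Li]C(=C)CCC=C(C)C | intermediate (not isolated)
4 | lithium (6-methylhepta-1,5-dien-2-yl)tri(propan-2-yloxy)borate | [Li+].C=C(CCC=C(C)C)[B-](OC(C)C)(OC(C)C)OC(C)C | intermediate (not isolated)
5 | potassium trifluoro(6-methylhepta-1,5-dien-2-yl)borate | [K+].C=C(CCC=C(C)C)[B-](F)(F)F | intermediate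
6 | 5,6-dihydro-2H-pyran-2-one | O=C1C=CCCO1 | starting material
7 | (4S)-4-(6-methylhepta-1,5-dien-2-yl)oxan-2-one | C=C(CCC=C(C)C)[C@@H]1CC(=O)OCC1 | intermediate
8 | potassium (3S)-5-hydroxy-3-(6-methylhepta-1,5-dien-2-yl)pentanoate | [K+].C=C(CCC=C(C)C)[C@@H](CCO)CC(=O)[O-] | intermediate (not isolated)
9 | prop-2-enyl (3S)-5-hydroxy-3-(6-methylhepta-1,5-dien-2-yl)pentanoate | C=C(CCC=C(C)C)[C@@H](CCO)CC(=O)OCC=C | intermediate
10 | prop-2-enyl (3S)-3-(6-methylhepta-1,5-dien-2-yl)-5-oxopentanoate | C=C(CCC=C(C)C)[C@@H](CC=O)CC(=O)OCC=C | intermediate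
11 | neryl acetate, (2Z)-3,7-dimethylocta-2,6-dien-1-yl acetate | CC(C)=CCC/C(C)=C\COC(C)=O | starting material
12 | (2Z)-5-(3,3-dimethyloxiran-2-yl)-3-methylpent-2-en-1-yl acetate (racemic) | CC(=O)OC/C=C(/C)CCC1OC1(C)C | intermediate
13 | (2Z)-6-hydroxy-3,7-dimethylocta-2,7-dien-1-yl acetate (racemic) | CC(=O)OC/C=C(/C)CCC(O)C(C)=C | intermediate
14 | (chloromethyl)dimethyl(propan-2-yloxy)silane | CC(C)O[Si](C)(C)CCl | starting material
15 | chlorido{[dimethyl(propan-2-yloxy)silyl]methyl}magnesium | CC(C)O[Si](C)(C)C[Mg]Cl | intermediate (not isolated)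
16 | (6Z)-9-[dimethyl(propan-2-yloxy)silyl]-2,6-dimethylnona-1,6-dien-3-ol | CC(C)O[Si](C)(C)CC/C=C(/C)CCC(O)C(C)=C | intermediate (not isolated)
17 | (3Z)-4,8-dimethylnona-3,8-diene-1,7-diol (racemic) | OCC/C=C(/C)CCC(O)C(C)=C | intermediate
18 | (3Z)-7-hydroxy-4,8-dimethylnona-3,8-dien-1-yl 4-methylbenzenesulfonate | Cc1ccc(cc1)S(=O)(=O)OCC/C=C(/C)CCC(O)C(C)=C | intermediate
19 | methyl 2-(diethoxyphosphoryl)acetate | CCOP(=O)(OCC)CC(=O)OC | starting material
20 | sodium salt of methyl 2-(diethoxyphosphoryl)acetate | [Na+].CCOP(=O)(OCC)[CH-]C(=O)OC | intermediate (not isolated)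
21 | methyl (5Z)-2-(diethoxyphosphoryl)-9-hydroxy-6,10-dimethylundeca-5,10-dienoate | CCOP(=O)(OCC)C(CC/C=C(/C)CCC(O)C(C)=C)C(=O)OC | intermediate
22 | prop-2-enyl (3S,5E,9Z)-13-hydroxy-6-(methoxycarbonyl)-10,14-dimethyl-3-(6-methylhepta-1,5-dien-2-yl)pentadeca-5,9,14-trienoate | C=C(CCC=C(C)C)[C@@H](C/C=C(/C(=O)OC)CC/C=C(/C)CCC(O)C(C)=C)CC(=O)OCC=C | intermediate
23 | (3S,5E,9Z)-13-hydroxy-6-(methoxycarbonyl)-10,14-dimethyl-3-(6-methylhepta-1,5-dien-2-yl)pentadeca-5,9,14-trienoic acid | C=C(CCC=C(C)C)[C@@H](C/C=C(/C(=O)OC)CC/C=C(/C)CCC(O)C(C)=C)CC(=O)O | intermediate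
24 | mixed anhydride of acid 23 with 2,4,6-trichlorobenzoic acid | C=C(CCC=C(C)C)[C@@H](C/C=C(/C(=O)OC)CC/C=C(/C)CCC(O)C(C)=C)CC(=O)OC(=O)c1c(Cl)cc(Cl)cc1Cl | intermediate (not isolated)
25 | methyl (4S,6E,10Z)-11-methyl-4-(6-methylhepta-1,5-dien-2-yl)-2-oxo-14-(prop-1-en-2-yl)-1-oxacyclotetradeca-6,10-diene-7-carboxylate | C=C(CCC=C(C)C)[C@H]1C/C=C(/C(=O)OC)CC/C=C(/C)CCC(C(C)=C)OC(=O)C1 | intermediate
26 | trimethylsilyl ketene acetal of lactone 25 (C14=C(OSiMe3)–O–C11) | C=C(CCC=C(C)C)[C@H]1C/C=C(/C(=O)OC)CC/C=C(/C)CCC(C(C)=C)OC(O[Si](C)(C)C)=C1 | intermediate (not isolated)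
27 | trimethylsilyl ester of acid 28 | C=C(CCC=C(C)C)[C@H]1C/C=C(/C(=O)OC)CC/C=C(/C)CC/C=C(\C)CC1C(=O)O[Si](C)(C)C | intermediate (not isolated)
28 | (1S,3E,7Z,11E)-4-(methoxycarbonyl)-8,12-dimethyl-1-(6-methylhepta-1,5-dien-2-yl)cyclotetradeca-3,7,11-triene-14-carboxylic acid | C=C(CCC=C(C)C)[C@H]1C/C=C(/C(=O)OC)CC/C=C(/C)CC/C=C(\C)CC1C(=O)O | intermediate
29 | 2-thioxopyridin-1(2H)-yl ester of acid 28 | C=C(CCC=C(C)C)[C@H]1C/C=C(/C(=O)OC)CC/C=C(/C)CC/C=C(\C)CC1C(=O)On2ccccc2=S | intermediate (not isolated)
30 | methyl (1R,3E,7Z,11E)-8,12-dimethyl-1-(6-methylhepta-1,5-dien-2-yl)cyclotetradeca-3,7,11-triene-4-carboxylate | C=C(CCC=C(C)C)[C@H]1C/C=C(/C(=O)OC)CC/C=C(/C)CC/C=C(\C)CC1 | target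

**Step count.** Total: 15 steps. Longest linear sequence: 10 steps (steps 1–5 then 11–15 from ketone 1; the neryl acetate branch, steps 6–10 then 11–15, is equally long).

**Steps most likely to fail**

Step 14. The enolisation may not discriminate between the lactone and the γ-position of the enoate, or the ring-bound chair may react slowly or lose E selectivity. In the fallback the same [3,3] bond construction is carried out on an open-chain ester that contains no enoate, and the ring is closed afterwards by olefination. It sets out from potassium salt 8 (made from lactone 7 as in step 4) and from tosylate 18, and returns to the route at target 30. Silylation of 8 (TBSCl, imidazole, DMF) should give the bis-silyl compound F1, and mild cleavage of its silyl ester (K2CO3, MeOH/H2O) the silyloxy acid F2. Steglich esterification of F2 with the C11 carbinol of 18 (DCC, DMAP, CH2Cl2) gives the allylic ester F3. Ireland–Claisen rearrangement (lithium diisopropylamide, TMSCl/Et3N, THF, −78 °C to rt) should proceed through the silyl ketene acetal F4 and the trimethylsilyl ester F5 to the open-chain acid F6 with the E C11–C12 alkene, since the chair is unconstrained. Barton decarboxylation as in step 15, through the thiohydroxamate ester F7, gives the tosylate F8. Alkylation of sodium salt 20 with F8 (DMF, 65 °C) gives the phosphonate F9, desilylation (TBAF, AcOH, THF) the primary alcohol F10, and TEMPO/PhI(OAc)2 oxidation the aldehyde F11. An intramolecular Horner–Wadsworth–Emmons reaction (LiCl, DBU, MeCN, high dilution) then closes C3–C4 to give 30.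

Step 8. The Grignard reagent may attack the acetate carbonyl instead of the allylic carbon, may react in the SN2′ sense, or the Z alkene may erode through allylcopper equilibration. The fallback replaces the allylic substitution by an oxidation, methylenation and hydroboration homologation. It sets out from hydroxy acetate 13 and returns at diol 17. Silylation (TBSCl, imidazole, DMF) gives the silyl ether F12, and methanolysis of the acetate (K2CO3, MeOH) the allylic alcohol F13. TEMPO/PhI(OAc)2 oxidation gives the Z enal F14, and Wittig methylenation (Ph3P=CH2, THF, −78 to 0 °C) the triene F15. Hydroboration of the monosubstituted alkene with disiamylborane followed by NaOH/H2O2 gives the homoallylic alcohol F16, and TBAF then gives 17.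

Step 11. The E selectivity may be insufficient and the olefination slow with the α-branched phosphonate. The fallback uses an α-branched stabilised phosphorus ylide, which reacts with aldehydes under neutral conditions with a strong intrinsic E preference. It sets out from tosylate 18 and aldehyde 10 and returns at enoate 22. Finkelstein exchange (NaI, acetone) gives the iodide F17. Alkylation of methyl (triphenylphosphoranylidene)acetate (2 equiv, MeCN, reflux) proceeds through the phosphonium iodide F18, which the second equivalent of ylide deprotonates to the ylide F19. Wittig reaction of F19 with 10 (toluene, 80 °C) should give 22.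

**Further compounds**

F1 | step 14 | tert-butyldimethylsilyl (3S)-5-[(tert-butyldimethylsilyl)oxy]-3-(6-methylhepta-1,5-dien-2-yl)pentanoate | C=C(CCC=C(C)C)[C@@H](CCO[Si](C)(C)C(C)(C)C)CC(=O)O[Si](C)(C)C(C)(C)C
F2 | step 14 | (3S)-5-[(tert-butyldimethylsilyl)oxy]-3-(6-methylhepta-1,5-dien-2-yl)pentanoic acid | C=C(CCC=C(C)C)[C@@H](CCO[Si](C)(C)C(C)(C)C)CC(=O)O
F3 | step 14 | ester of acid F2 with the C11 carbinol of tosylate 18 | C=C(CCC=C(C)C)[C@@H](CCO[Si](C)(C)C(C)(C)C)CC(=O)OC(CC/C(C)=C\CCOS(=O)(=O)c1ccc(C)cc1)C(C)=C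
F4 | step 14 | trimethylsilyl ketene acetal of ester F3 | C=C(CCC=C(C)C)[C@@H](CCO[Si](C)(C)C(C)(C)C)C=C(O[Si](C)(C)C)OC(CC/C(C)=C\CCOS(=O)(=O)c1ccc(C)cc1)C(C)=C
F5 | step 14 | trimethylsilyl ester of acid F6 | C=C(CCC=C(C)C)[C@@H](CCO[Si](C)(C)C(C)(C)C)C(C/C(C)=C/CC/C(C)=C\CCOS(=O)(=O)c1ccc(C)cc1)C(=O)O[Si](C)(C)C
F6 | step 14 | open-chain C14 acid with E C11–C12 and Z C7–C8 alkenes, C3 silyl ether and C5 tosylate | C=C(CCC=C(C)C)[C@@H](CCO[Si](C)(C)C(C)(C)C)C(C/C(C)=C/CC/C(C)=C\CCOS(=O)(=O)c1ccc(C)cc1)C(=O)O
F7 | step 14 | 2-thioxopyridin-1(2H)-yl ester of acid F6 | C=C(CCC=C(C)C)[C@@H](CCO[Si](C)(C)C(C)(C)C)C(C/C(C)=C/CC/C(C)=C\CCOS(=O)(=O)c1ccc(C)cc1)C(=O)On1ccccc1=S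
F8 | step 14 | decarboxylated open-chain tosylate (C3 silyl ether, C5 tosylate) | C=C(CCC=C(C)C)[C@@H](CCO[Si](C)(C)C(C)(C)C)CC/C(C)=C/CC/C(C)=C\CCOS(=O)(=O)c1ccc(C)cc1
F9 | step 14 | open-chain C4 phosphonoacetate with C3 silyl ether | C=C(CCC=C(C)C)[C@@H](CCO[Si](C)(C)C(C)(C)C)CC/C(C)=C/CC/C(C)=C\CCC(C(=O)OC)P(=O)(OCC)OCC
F10 | step 14 | open-chain C4 phosphonoacetate with free C3 alcohol | C=C(CCC=C(C)C)[C@@H](CCO)CC/C(C)=C/CC/C(C)=C\CCC(C(=O)OC)P(=O)(OCC)OCC
F11 | step 14 | open-chain C3 aldehyde with C4 phosphonoacetate | C=C(CCC=C(C)C)[C@@H](CC=O)CC/C(C)=C/CC/C(C)=C\CCC(C(=O)OC)P(=O)(OCC)OCC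
F12 | step 8 | (2Z)-6-[(tert-butyldimethylsilyl)oxy]-3,7-dimethylocta-2,7-dien-1-yl acetate | CC(=O)OC/C=C(/C)CCC(O[Si](C)(C)C(C)(C)C)C(C)=C
F13 | step 8 | (2Z)-6-[(tert-butyldimethylsilyl)oxy]-3,7-dimethylocta-2,7-dien-1-ol | OC/C=C(/C)CCC(O[Si](C)(C)C(C)(C)C)C(C)=C
F14 | step 8 | (2Z)-6-[(tert-butyldimethylsilyl)oxy]-3,7-dimethylocta-2,7-dienal | O=C/C=C(/C)CCC(O[Si](C)(C)C(C)(C)C)C(C)=C
F15 | step 8 | tert-butyl{[(6Z)-2,6-dimethylnona-1,6,8-trien-3-yl]oxy}dimethylsilane | C=C/C=C(/C)CCC(O[Si](C)(C)C(C)(C)C)C(C)=C
F16 | step 8 | (3Z)-7-[(tert-butyldimethylsilyl)oxy]-4,8-dimethylnona-3,8-dien-1-ol | OCC/C=C(/C)CCC(O[Si](C)(C)C(C)(C)C)C(C)=C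
F17 | step 11 | (6Z)-9-iodo-2,6-dimethylnona-1,6-dien-3-ol | C=C(C)C(O)CC/C(C)=C\CCI
F18 | step 11 | [(5Z)-9-hydroxy-1-methoxy-6,10-dimethyl-1-oxoundeca-5,10-dien-2-yl]triphenylphosphonium iodide | [I-].COC(=O)C(CC/C=C(/C)CCC(O)C(C)=C)[P+](c1ccccc1)(c1ccccc1)c1ccccc1
F19 | step 11 | methyl (5Z)-9-hydroxy-6,10-dimethyl-2-(triphenylphosphoranylidene)undeca-5,10-dienoate | COC(=O)C(CC/C=C(/C)CCC(O)C(C)=C)=P(c1ccccc1)(c1ccccc1)c1ccccc1
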